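**Amounts first.** Each flask is charged with substrate and other conformer, and I count what stands in it in molar amounts, not percent.

| flask | substrate | other conformer | remark | time |
|---|---|---|---|---|
| violet | 0.10 M | 0.20 M | run made earlier |  |
| amber | 0.40 M | 0.20 M | run made earlier |  |
| flask | 0.20 M | 0.200 M |  | 15 d |

| run | time / d | isomer of the product / % | target / % |
|---|---|---|---|
| violet | 0.625 | 45.8 | 10.5 |
| violet | 1.04 | 56.9 | 10.9 |
| violet | 1.67 | 64.4 | 11.0 |
| violet | 2.50 | 66.5 | 10.6 |
| violet | 4.00 | 67.0 | 11.1 |
| violet | 6.00 | 66.9 | 10.5 |
| violet | 10.0 | 67.8 | 11.0 |
| amber | 1.25 | 36.0 | 5.6 |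
| amber | 2.50 | 40.7 | 7.4 |
| amber | 4.00 | 40.1 | 6.3 |
| amber | 5.00 | 40.1 | 5.6 |
| amber | 6.00 | 41.3 | 7.1 |
| amber | 8.00 | 40.4 | 7.2 |
| amber | 10.0 | 40.7 | 6.3 |

(readings scatter by 0.5 percentage points)

- share of isomer of the product in isomer of the product plus target at 8.0 min
- share of isomer of the product in isomer of the product plus target at 6.0 h
- share of isomer of the product in isomer of the product plus target at 15 d

- percentages count the substrate that a species holds: one side product counts as two
- the numbers in the tables scatter with a standard deviation of 0.5 percentage points
- on the list of suspects stand: substrate + target -> side product; substrate <-> other conformer; substrate -> target; other conformer -> isomer of the product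

**Turned round.** The asked share r, a selectivity, would reverse if a flask ended with more target than isomer of the product. So I ask how much target a run holds. The last readings give 0.0330 M in the violet run and 0.0378 M in the amber run, although their substrate charges are 0.10 M and 0.40 M. The amount of target at which a run levels off, the target ceiling T_c, I take as their mean, 0.0354 M.

**My reckoning.** The last readings put isomer of the product at the charged other conformer plus an excess X: 0.00340 M in violet and 0.0442 M in amber. Interpolating on the substrate charge gives 0.0170 M for the flask, so I estimate its final isomer of the product, I, at 0.217 M. The opposite outcome needs I below T_c, but this I stands 6.13 times above it. Then r = I/(I + T_c) gives 86.0 % at 15 d.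

**The forecast.** It gives 13 % at 8.0 min, with a range up to 27 %, then 69 % at 6.0 h and 85.1 % at 15 d; my figure is a little higher. Of the early time it says: “The ratio is therefore poorly fixed”.

**The result.** The flask gives 49.5 %, 69.9 % and 85.4 %. The early share lies above the forecast's range; the other two lie inside theirs.

    substrate + target → side product (k = 5.30 × 10⁻⁴ M⁻¹ s⁻¹)
    substrate ⇌ other conformer (K = 3.50, k = 8.00 × 10⁻⁶ s⁻¹)
    substrate → target (k = 2.10 × 10⁻⁵ s⁻¹)
    other conformer → isomer of the product (k = 2.00 × 10⁻⁵ s⁻¹)

**One reason.** The flask's target ends at 9.29 % of the charge, where T_c gives 8.85 %. Taking away substrate + target → side product lowers the share at 15 d from 85.4 % to 58.9 %. So that step is one part of what keeps target small beside isomer of the product in this flask, not the whole of it.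

**Second flask.** For the neighbour flask with 0.080 M of other conformer, T_c and the same X give a share of 73.3 % and target at 12.6 % of the charge. The computed neighbour gives 74.5 % and 13.1 %.

Readings and results were computed on assumed constants; noise was put on by code.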